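## The problem

Target 12 is a 1-benzofuran-2,6-dione. A five-membered lactone (ring A: O1, C2, C3, C3a, C7a) is fused through C3a–C7a to a six-membered carbocycle (ring B: C3a, C4, C5, C6, C7, C7a) held at the quinone methide level, C3=C3a–C7a=C7–C6=O, with a second ring double bond C4=C5. Every carbon of ring B is substituted (phenyl at C4 and C7, methoxy at C5, ketone at C6, lactone oxygen at C7a), and the methide carbon C3 carries a 4-hydroxyphenyl group next to the C4 phenyl, so the periphery is crowded. There is no stereocentre and no double bond of definable geometry (C3=C3a lies inside ring A), so nothing has to be controlled stereochemically; the one sp3 centre that appears on the way, C3 of a leuco lactone, is erased by oxidation. The real task is to tell four oxygens apart: O1 acylated, O5 methylated, O6 a carbonyl and the aryl hydroxyl free, although O5 and O6 are neighbours on the same ring. The finished chromophore is fragile: the quinone methide is reduced by hydrogen or hydride and accepts nucleophiles, the lactone is an enol-type ester that hydroxide or alkoxide opens, and the hydroquinone- and catechol-level compounds that precede it are oxidised by air. A short synthesis is possible because O1, C7a, C3a and C3 are the four atoms of the oxadiene of an ortho-quinone methide, and C2 is a single carbon at the carboxyl level, which an isocyanide can deliver. The arene that corresponds to ring B, triol 3, has exactly one unsubstituted carbon, C3a, and it lies ortho to the C7a hydroxyl and para to the C6 hydroxyl, which is where a phenol reacts with an aldehyde.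

## Retrosynthesis

The last bond to be made is not part of the skeleton: the aryl O–H of 12 is traced to the triisopropylsilyl ether 11 (O–Si cut). A protecting group is needed because methylation must reach O5 only. Silicon is preferred to a benzyl ether because fluoride removes it without changing the oxidation level, whereas hydrogenolysis would reduce the quinone methide and force a re-oxidation; an acetal would not survive the acid of the earlier steps and an ester would need base. 11 is no simpler than 12, and the forward step asks only for a fluoride source that does not open the lactone.

The O5–CH3 bond is cut next, giving enol 10. Methylation is placed here and not earlier because 10 has exactly one hydroxyl: O6 is the ketone, O1 is in the lactone and the aryl oxygen is silylated. At the catechol level of 9 the O5 and O6 hydroxyls would be nearly equivalent. The forward reaction has to alkylate an acidic, hindered enol on oxygen without base.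

No skeletal bond is cut between 10 and the leuco lactone 9; two hydrogens (C3–H and one catechol O–H) are added. 9 is an ordinary aromatic benzofuran-2(3H)-one without the electrophilic chromophore. The forward oxidation must give one tautomer, and the structure guarantees it: C6 is para to C3a and C5 is meta, so only O6 can become the quinone methide carbonyl.

The lactone carbonyl of 9 is traced to the amino carbon of 2-aminobenzofuran 8 (C2=O exchanged for C2–N, the oxygen coming from water). This exposes C2 as a carbon of isocyanide origin. Keeping C2 as the carboxyl group of a preformed arylacetic or mandelic acid would cut only C3–C3a and O1–C2 and would need that acid to be made first. Forward, a cyclic ketene N,O-acetal has to be hydrolysed in acid while a catechol is kept from air.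

Three bonds of 8 are then cut at once: C3–C3a, C2–C3 and O1–C2. C3 with its aryl group becomes the carbonyl carbon of aldehyde 5, C2 becomes the carbon of tert-butyl isocyanide 6, and what is left is triol 3, which holds all of ring B with both phenyl groups and all three oxygens. Ortho-quinone methide 7 links them. Against two-bond cuts, this one reduces the target to three small pieces, makes all three bonds at the one free ring position, and never has to attach O1 to the ring. The forward reaction asks for hydroxyalkylation at a carbon next to a phenyl group, for 7 to be trapped by 6 faster than by 3, and for exclusion of air.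

Triol 3 is traced through triacetate 2 to 2,5-diphenyl-1,4-benzoquinone 1 by cutting the C6–O bond. The two carbonyl oxygens of 1 become O5 and O1, acetate adds to one of the two equivalent CH carbons to supply O6, and the other CH is left as C3a. 1 is bought, and with it both phenyl–ring bonds. Aldehyde 5 comes from 4-hydroxybenzaldehyde 4 by O–Si bond formation.

## Roads not taken

Alternative 1: The cut is at the two aryl–ring bonds C4–phenyl and C7–phenyl. The 4,7-dibromo quinone methide lactone A2, with O5 already methylated and the aryl hydroxyl as its acetate, would be coupled twice with phenylboronic acid A3 under Suzuki–Miyaura conditions (zerovalent palladium, fluoride base, dioxane) to give A1, the acetate of the target; no ring closes.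
- Merits: any pair of aryl groups could be put on a common late intermediate, and C–Br bonds on an electron-poor quinoid ring add readily to palladium.
- Weak points: both couplings are at carbons flanked on both sides (C4 between C5–OMe and C3a, beside the C3 aryl group; C7 between the C6 ketone and C7a). Fluoride and boronate meet an aryl acetate, an enol lactone and an electrophilic quinone methide. The quinoid can oxidise zerovalent palladium or be attacked by phosphines. A2 itself still needs ring A and the oxygen pattern to be built, with two bromine atoms carried through.
- Comparison: Alternative 1 is the better plan where analogues with other C4/C7 aryl groups are wanted. The chosen plan has only brevity to set against that: both phenyl groups are bought with quinone 1 and no metal-catalysed step touches the chromophore.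

Alternative 2: Here ring B is made, not bought, and the cut is the C3a–C7a bond. Cyclobutenone A5 would be reached from diisopropyl squarate A6 by two successive organolithium additions (phenyl, then 1-phenylvinyl, with acidic rearrangement of the first adduct in between) and O-methylation of the tertiary alkoxide. On heating in toluene A5 would open in a 4π electrocyclic step and reclose in a 6π step, the ketene carbon so formed (C7a) bonding to the vinyl terminus (C3a); tautomerisation would give phenol A4.
- Merits: A4 carries O5 as the methyl ether and O6 as an isopropyl ether from the outset, so the regiochemistry of methylation is settled by construction, and the thermal cascade is reliable.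
- Weak points: A4 is only ring B. Ring A and the C3 aryl group would still have to be annulated at the C3a–H/C7a–OH pair, the isopropyl ether removed next to a methyl ether, and the product oxidised, after some four steps spent on a ring that quinone 1 supplies in two.
- Comparison: the chosen plan concedes the built-in O5/O6 differentiation and answers it with 10, in which O5–H is the only hydroxyl left, so one methylation does the same job on a shorter route.

Alternative 3: The cut is C3–C3a and O1–C7a. 3,6-Diphenylbenzene-1,2-diol A8 would be oxidised at a graphite anode in buffered aqueous acetonitrile to ortho-quinone A10. The arylmalonic acid A9 adds through carbon at C3a, re-oxidation lets a carboxylate oxygen add at C7a and close ring A, and decarboxylation and a last anodic oxidation would deliver A7, the benzyl ether analogue of 10.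
- Merits: in step count it beats the chosen plan. One operation would replace steps 4 to 6, no isocyanide and no hydrolysis is needed, and the oxidant is the electrode.
- Weak points: the nucleophile is the tertiary carbon of A9 and must attack a ring carbon next to a phenyl group, building a quaternary centre in the bond-forming event. Arylmalonic acids lose CO2 easily and their carboxylates are themselves oxidised at an anode. The second bond is a C–O bond to the other phenyl-flanked ring carbon, in competition with water. A8 needs its own arylation sequence. The benzyl ether of A7 could later be removed only with reduction of the quinone methide.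
- Comparison: against the shorter count the chosen plan sets a C–C bond formation in which an aldehyde carbon, not a quaternary centre, is attached at a position activated by two hydroxyls. O1 is already on the arene, so no C–O bond to ring B has to be made, and the three components are bought or lie two steps from quinone 1.

Key step: step 4

Assumption: 12 is taken as the tautomer drawn (C6 ketone, free aryl hydroxyl), and aldehyde 5 is made in one step in case it cannot be bought.

## Route

Step 1
Reactants: 1 2,5-diphenylcyclohexa-2,5-diene-1,4-dione (2,5-diphenyl-1,4-benzoquinone)
Product: 2 3,6-diphenylbenzene-1,2,4-triyl triacetate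
Conditions: Ac2O, BF3·OEt2, 45 °C
Reagents that add atoms: acetic anhydride, CC(=O)OC(C)=O
Why: Thiele–Winter acetoxylation: the Lewis-acid-activated quinone takes acetate in a 1,4-addition at one of its two symmetry-equivalent CH carbons and the acetoxyhydroquinone is acetylated in the same pot; the product is no longer a quinone, so a second acetoxylation cannot follow.

Step 2
Reactants: 2 3,6-diphenylbenzene-1,2,4-triyl triacetate
Product: 3 3,6-diphenylbenzene-1,2,4-triol
Conditions: conc. HCl (cat.), degassed MeOH, reflux, Ar; evaporation, used at once
Reagents that add atoms: none
Why: Acid-catalysed transesterification of three aryl acetates, with methyl acetate distilling off; base is avoided because the triol anion would be oxidised by traces of air.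

Step 3
Reactants: 4 4-hydroxybenzaldehyde
Product: 5 4-[(triisopropylsilyl)oxy]benzaldehyde
Conditions: TIPSCl, imidazole, DMF, rt
Reagents that add atoms: chlorotriisopropylsilane, CC(C)[Si](Cl)(C(C)C)C(C)C
Why: Standard imidazole-promoted silylation of a phenol; the hindered triisopropylsilyl aryl ether is chosen because it should resist the Brønsted acid of steps 4 and 5 and leaves with fluoride at the end without any redox change.

Step 4
Reactants: 3 3,6-diphenylbenzene-1,2,4-triol; 5 4-[(triisopropylsilyl)oxy]benzaldehyde; 6 tert-butyl isocyanide (2-isocyano-2-methylpropane)
Product: 8 2-(tert-butylamino)-4,7-diphenyl-3-{4-[(triisopropylsilyl)oxy]phenyl}-1-benzofuran-5,6-diol, via ortho-quinone methide 7 (not isolated)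
Conditions: 6 (2.5 equiv), CSA (0.2 equiv), 4 Å MS, PhMe, 90 °C, sealed tube, Ar
Reagents that add atoms: none
Why: Camphorsulfonic acid activates aldehyde 5 for Friedel–Crafts hydroxyalkylation of 3 at C3a, the only unsubstituted ring carbon and the one activated by the ortho (C7a) and para (C6) hydroxyls, and the carbinol loses water to give ortho-quinone methide 7 (or its para-quinoid tautomer through O6, which has the same electrophilic carbon). The divalent carbon of isocyanide 6 adds to the methide carbon C3 and restores the arene, the nitrilium ion is captured by the C7a hydroxyl in a 5-exo-dig closure of ring A, and a proton shift from C3 to nitrogen gives the aromatic 2-aminofuran, so C3–C3a, C2–C3 and O1–C2 are made in one operation. The closest known reaction is the formal (4+1) cycloaddition of isocyanides with ortho-quinone methides generated in situ from electron-rich phenols or naphthols and aromatic aldehydes, which gives 2-aminobenzofurans. No stereocentre is formed. The step needs site selectivity and chemoselectivity: the substitution pattern of 3 forces the site, only the C7a hydroxyl is within reach of the nitrilium carbon, and the excess of 6 together with the crowding around C3a of a second triol should keep trapping of 7 by 3 from competing. The sieves remove the water that would hydrate the isocyanide or the nitrilium ion, and an amide formed that way would in any case lactonise to 9 in step 5. Argon is needed because 3 and 8 are oxidised by air.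

Step 5
Reactants: 8 2-(tert-butylamino)-4,7-diphenyl-3-{4-[(triisopropylsilyl)oxy]phenyl}-1-benzofuran-5,6-diol
Product: 9 rac-5,6-dihydroxy-4,7-diphenyl-3-{4-[(triisopropylsilyl)oxy]phenyl}-1-benzofuran-2(3H)-one
Conditions: 1 M aq HCl, degassed THF, 40 °C, Ar
Reagents that add atoms: water, O
Why: The 2-aminofuran is a cyclic ketene N,O-acetal: protonation at C3 gives an O-aryl imidate salt, water adds at C2 and tert-butylamine leaves, which is ordinary acidic imidate hydrolysis to the ester, here the lactone. C3 becomes a stereocentre but is formed racemic and is erased in step 6.

Step 6
Reactants: 9 rac-5,6-dihydroxy-4,7-diphenyl-3-{4-[(triisopropylsilyl)oxy]phenyl}-1-benzofuran-2(3H)-one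
Product: 10 5-hydroxy-4,7-diphenyl-3-{4-[(triisopropylsilyl)oxy]phenyl}-1-benzofuran-2,6-dione
Conditions: Ag2O (1.1 equiv), Na2SO4, CH2Cl2, rt, dark
Reagents that add atoms: none
Why: Two-electron oxidation of a catechol by Ag2O, the classical reagent for ortho-quinones and quinone methides; the 5,6-quinone first formed enolises through its acidic C3–H (vinylogous to the C5 carbonyl, doubly benzylic and alpha to the lactone carbonyl) to the conjugated quinone methide. Because C5 is meta to C3a, only O6 can become the carbonyl, so a single tautomer with one free hydroxyl (O5) should result.

Step 7
Reactants: 10 5-hydroxy-4,7-diphenyl-3-{4-[(triisopropylsilyl)oxy]phenyl}-1-benzofuran-2,6-dione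
Product: 11 5-methoxy-4,7-diphenyl-3-{4-[(triisopropylsilyl)oxy]phenyl}-1-benzofuran-2,6-dione
Conditions: TMSCHN2 (hexanes), PhMe–MeOH 4:1, 0 °C to rt
Reagents that add atoms: (trimethylsilyl)diazomethane, C[Si](C)(C)C=[N+]=[N-]
Why: O-methylation of an acidic enol (an alpha-hydroxy enone vinylogous to the lactone carbonyl) by a diazoalkane: proton transfer from O5–H gives a methyldiazonium ion next to the oxyanion, which is methylated. No base is present, so lactone and silyl ether are left alone, and the carbon termini of the ambident anion (C4, C3) are fully substituted.

Step 8
Reactants: 11 5-methoxy-4,7-diphenyl-3-{4-[(triisopropylsilyl)oxy]phenyl}-1-benzofuran-2,6-dione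
Product: 12 3-(4-hydroxyphenyl)-5-methoxy-4,7-diphenyl-1-benzofuran-2,6-dione
Conditions: HF·pyridine, THF, 0 °C to rt
Reagents that add atoms: none
Why: Fluoride-driven cleavage of an aryl silyl ether under mildly acidic, non-reducing conditions, which should neither open the lactone nor change the oxidation level of the quinone methide; the C5 enol methyl ether is inert to the reagent.

## Compound list

1 | 2,5-diphenylcyclohexa-2,5-diene-1,4-dione | O=C1C=C(c2ccccc2)C(=O)C=C1c1ccccc1 | starting material
2 | 3,6-diphenylbenzene-1,2,4-triyl triacetate | CC(=O)Oc1cc(-c2ccccc2)c(OC(C)=O)c(OC(C)=O)c1-c1ccccc1 | intermediate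
3 | 3,6-diphenylbenzene-1,2,4-triol | Oc1cc(-c2ccccc2)c(O)c(O)c1-c1ccccc1 | intermediate
4 | 4-hydroxybenzaldehyde | O=Cc1ccc(O)cc1 | starting material
5 | 4-[(triisopropylsilyl)oxy]benzaldehyde | O=Cc1ccc(O[Si](C(C)C)(C(C)C)C(C)C)cc1 | intermediate
6 | tert-butyl isocyanide (2-isocyano-2-methylpropane) | [C-]#[N+]C(C)(C)C | starting material
7 | 3,4-dihydroxy-2,5-diphenyl-6-{4-[(triisopropylsilyl)oxy]benzylidene}cyclohexa-2,4-dien-1-one (ortho-quinone methide of step 4, not isolated, alkene geometry not defined) | O=C1C(=Cc2ccc(O[Si](C(C)C)(C(C)C)C(C)C)cc2)C(c2ccccc2)=C(O)C(O)=C1c1ccccc1 | intermediate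
8 | 2-(tert-butylamino)-4,7-diphenyl-3-{4-[(triisopropylsilyl)oxy]phenyl}-1-benzofuran-5,6-diol | CC(C)(C)Nc1oc2c(-c3ccccc3)c(O)c(O)c(-c3ccccc3)c2c1-c1ccc(O[Si](C(C)C)(C(C)C)C(C)C)cc1 | intermediate
9 | rac-5,6-dihydroxy-4,7-diphenyl-3-{4-[(triisopropylsilyl)oxy]phenyl}-1-benzofuran-2(3H)-one (racemic at C3) | O=C1Oc2c(-c3ccccc3)c(O)c(O)c(-c3ccccc3)c2C1c1ccc(O[Si](C(C)C)(C(C)C)C(C)C)cc1 | intermediate
10 | 5-hydroxy-4,7-diphenyl-3-{4-[(triisopropylsilyl)oxy]phenyl}-1-benzofuran-2,6-dione | OC1=C(c2ccccc2)C2=C(c3ccc(O[Si](C(C)C)(C(C)C)C(C)C)cc3)C(=O)OC2=C(c2ccccc2)C1=O | intermediate
11 | 5-methoxy-4,7-diphenyl-3-{4-[(triisopropylsilyl)oxy]phenyl}-1-benzofuran-2,6-dione | COC1=C(c2ccccc2)C2=C(c3ccc(O[Si](C(C)C)(C(C)C)C(C)C)cc3)C(=O)OC2=C(c2ccccc2)C1=O | intermediate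
12 | 3-(4-hydroxyphenyl)-5-methoxy-4,7-diphenyl-1-benzofuran-2,6-dione | COC1=C(c2ccccc2)C2=C(c3ccc(O)cc3)C(=O)OC2=C(c2ccccc2)C1=O | target

## Step count and weak points

Total step count: 8. Longest linear sequence: 7 steps (1 to 12 through steps 1, 2, 4, 5, 6, 7 and 8); step 3 is a one-step side branch.

Step 4 (key step). The hydroxyalkylation may be slow because C3a lies next to the C4-side phenyl group. The triol may be oxidised by adventitious air to the hydroxyquinone level, where it is no longer a nucleophile. The acid may consume the isocyanide by hydration or oligomerisation before 7 forms. The aldehyde may be tied up reversibly as an acetal of the C5/C6 catechol, and part of the silyl ether may be lost in the hot acid. Fallback, from 3 back to 9: the isocyanide is given up and C3–C2 is brought in as a mandelic acid. Triol 3 would be heated with commercial racemic 4-hydroxymandelic acid and p-TsOH in acetic acid under argon. The para-hydroxybenzyl cation alkylates C3a (Friedel–Crafts) and the carboxylic acid lactonises onto the C7a hydroxyl, giving rac-5,6-dihydroxy-3-(4-hydroxyphenyl)-4,7-diphenyl-1-benzofuran-2(3H)-one F1. Its unhindered aryl hydroxyl would then be silylated with TIPSCl and imidazole in preference to the two catechol hydroxyls, each of which sits between a phenyl group and an oxygen. This returns to 9 and bypasses steps 4 and 5.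

Step 1. Acetoxylation may stall because both enone units of 1 are hindered and stabilised by conjugation with the phenyl groups, and reductive acetylation to the diacetate may compete. Fallback, from 1 back to 3: Weitz–Scheffer epoxidation of 1 (H2O2, Na2CO3, aqueous dioxane) would give racemic 1,4-diphenyl-7-oxabicyclo[4.1.0]hept-3-ene-2,5-dione F2. Cold concentrated H2SO4 isomerises such quinone epoxides to hydroxyquinones, here 2-hydroxy-3,6-diphenylcyclohexa-2,5-diene-1,4-dione F3. Reduction of F3 with Na2S2O4 in EtOAc–water gives 3 directly, so step 2 is bypassed as well.

Step 5. The electron-rich aminofuran catechol may be oxidised by air before or during hydrolysis. The tetrahedral intermediate may open to the N-tert-butyl amide, which lactonises only slowly, and prolonged warming in acid may start to remove the silyl group. Fallback, from 8 back to 10: the order of hydrolysis and oxidation is exchanged. Crude 8 would be oxidised at once with Ag2O to the iminolactone 2-(tert-butylimino)-5-hydroxy-4,7-diphenyl-3-{4-[(triisopropylsilyl)oxy]phenyl}-1-benzofuran-6(2H)-one F4, which is at the air-stable quinone methide level and can be purified. Hydrolysis of its N-tert-butyl imidate with aqueous acetic acid in THF then gives 10, bypassing 9 and step 6.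

## Further compounds

F1 | step 4 | rac-5,6-dihydroxy-3-(4-hydroxyphenyl)-4,7-diphenyl-1-benzofuran-2(3H)-one | O=C1Oc2c(-c3ccccc3)c(O)c(O)c(-c3ccccc3)c2C1c1ccc(O)cc1
F2 | step 1 | rac-1,4-diphenyl-7-oxabicyclo[4.1.0]hept-3-ene-2,5-dione | O=C1C=C(c2ccccc2)C(=O)C2OC12c1ccccc1
F3 | step 1 | 2-hydroxy-3,6-diphenylcyclohexa-2,5-diene-1,4-dione | O=C1C=C(c2ccccc2)C(=O)C(O)=C1c1ccccc1
F4 | step 5 | 2-(tert-butylimino)-5-hydroxy-4,7-diphenyl-3-{4-[(triisopropylsilyl)oxy]phenyl}-1-benzofuran-6(2H)-one (imine geometry not defined) | CC(C)(C)N=C1OC2=C(c3ccccc3)C(=O)C(O)=C(c3ccccc3)C2=C1c1ccc(O[Si](C(C)C)(C(C)C)C(C)C)cc1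
A1 | alternative 1 | 4-(5-methoxy-2,6-dioxo-4,7-diphenyl-1-benzofuran-3-yl)phenyl acetate | COC1=C(c2ccccc2)C2=C(c3ccc(OC(C)=O)cc3)C(=O)OC2=C(c2ccccc2)C1=O
A2 | alternative 1 | 4-(4,7-dibromo-5-methoxy-2,6-dioxo-1-benzofuran-3-yl)phenyl acetate | COC1=C(Br)C2=C(c3ccc(OC(C)=O)cc3)C(=O)OC2=C(Br)C1=O
A3 | alternative 1 | phenylboronic acid | OB(O)c1ccccc1
A4 | alternative 2 | 4-methoxy-2,5-diphenyl-3-(propan-2-yloxy)phenol | COc1c(OC(C)C)c(-c2ccccc2)c(O)cc1-c1ccccc1
A5 | alternative 2 | rac-4-methoxy-2-phenyl-4-(1-phenylethenyl)-3-(propan-2-yloxy)cyclobut-2-en-1-one | COC1(C(=C)c2ccccc2)C(OC(C)C)=C(c2ccccc2)C1=O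
A6 | alternative 2 | 3,4-di(propan-2-yloxy)cyclobut-3-ene-1,2-dione (diisopropyl squarate) | CC(C)OC1=C(OC(C)C)C(=O)C1=O
A7 | alternative 3 | 3-[4-(benzyloxy)phenyl]-5-hydroxy-4,7-diphenyl-1-benzofuran-2,6-dione | OC1=C(c2ccccc2)C2=C(c3ccc(OCc4ccccc4)cc3)C(=O)OC2=C(c2ccccc2)C1=O
A8 | alternative 3 | 3,6-diphenylbenzene-1,2-diol | Oc1c(O)c(-c2ccccc2)ccc1-c1ccccc1
A9 | alternative 3 | 2-[4-(benzyloxy)phenyl]propanedioic acid | OC(=O)C(C(=O)O)c1ccc(OCc2ccccc2)cc1
A10 | alternative 3 | 3,6-diphenylcyclohexa-3,5-diene-1,2-dione | O=C1C(=O)C(c2ccccc2)=CC=C1c1ccccc1
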